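The data come from a simulation from invented constants; scatter was added.

In a closed flask of constant volume the charge is conserved: starting material left, product and whatever the readings miss add up to what went in.

all flasks: starting material 0.25 M

| flask | protic impurity | temperature | remark | time |
|---|---|---|---|---|
| dusk | 0.0063 M | −5 °C | run made earlier |  |
| noon | 0.0094 M | 20 °C | run made earlier |  |
| Wednesday's | 0.0125 M | 0 °C |  | 5.0 d |
| Sunday's | 0.0125 M | 40 °C |  | 5.0 d |
| Tuesday's | 0.0125 M | 20 °C |  | 5.0 d |

dusk run (percent of the starting material charged)

| time / d | product / % | starting material / % |
|---|---|---|
| 0.500 | 27.1 | 69.9 |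
| 1.25 | 63.0 | 33.4 |
| 2.50 | 94.1 | 2.7 |
| 4.00 | 97.6 | 0.6 |

noon run (percent of the starting material charged)

| time / h | product / % | starting material / % |
|---|---|---|
| 4.00 | 97.1 | 0 |
| 12.0 | 96.9 | 0 |
| 20.0 | 97.0 | 0.4 |
| 40.0 | 96.2 | 0 |

(scatter of a reading: 0.5 percentage points)

- the flask that comes out highest in amount of product, in percent of the starting material charged, or "all alike" when all lie within 1.5 percentage points (Wednesday's / Sunday's / Tuesday's / all alike)
- product at the end, in percent of the starting material charged, Wednesday's
- product at the end, in percent of the starting material charged, Sunday's
- product at the end, in percent of the starting material charged, Tuesday's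



Take the rate first, from the dusk run. Starting material falls by a fraction 0.602 d⁻¹ of the charge in the first interval, then 0.487 d⁻¹, then 0.246 d⁻¹. The rate thus sags by a factor 1.24, then 1.98, together 2.45. Even that last rate, held for 5.0 d, would cover 1.23 charges. Wednesday's flask, the coldest new one, is warmer than the dusk run. So expect the starting material to be consumed in each new flask, provided the added protic impurity does not slow it badly.

Now write the balance of protic impurity, the reagent charged in the smaller amount. Suppose each unit of it removes one unit of starting material. By charge it is then the limiting reagent of the loss, and the loss ceiling L, the charge of protic impurity over the charge of starting material, caps that loss. Once the starting material is consumed, product then equals the charge minus L times the spent share of the impurity. Read the test: the missing share averages 2.90 % in the dusk run, where L is 2.52 %, and 3.10 % in the noon run, where L is 3.76 %. Both shares are read off scattered readings, and the dusk share stands 0.38 percentage points above its L, against a scatter of 0.5 points on one reading. For the new flasks L is 5.00 %, so my reckoning puts product at 95.0 % or a little above in each.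

The forecast gives 95.5 % for Wednesday's, 95 % for Sunday's and 95.5 % for Tuesday's, hence all alike, since “the impurity consumes starting material roughly one-to-one”.

The flasks give 95.0 % for Wednesday's, 95.7 % for Sunday's and 95.1 % for Tuesday's, so all alike.

    starting material → product, rate k1*[starting material]/(1 + ([starting material]/sat1)) (0.0560 M, k = 4.90 h⁻¹, Ea = 95.0 kJ mol⁻¹)
    starting material + protic impurity → quenched substrate (k = 25.0 M⁻¹ h⁻¹, Ea = 69.0 kJ mol⁻¹)
    (constants at 20 °C)

At 5.00 d Sunday's flask still holds 14.0 % of its protic impurity, with 0 % starting material left. Put that into the balance: L times the spent share is 4.30 %, which leaves 95.7 % product.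

Take the neighbour of Sunday's flask with 0.031 M protic impurity: L is 12.4 %, which puts product at 87.6 % or a little above, and with 16 % of its impurity left the balance gives 89.6 %. The computed flask gives 89.6 %.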